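**Plan**

1. Locants follow the daucane skeleton: C1 quaternary ring-fusion carbon, C2 CH–O(angeloyl), C3 CH2, C4 C(OH)(i-Pr), C5 ring-fusion CH, C6 CH–O(anisoyl), C7 CH2, C8(Me)=C9, C10 CH2; ring A is the cyclopentane, ring B the cycloheptene.
2. Retrosynthetic cuts, in order: O–angeloyl; C8=C9 (ring B, metathesis); the O–O bond of a 2,3-dioxabicyclo[2.2.1]heptane that stands for the cis C2–O/C4–O pair; C2–C3 together with O–C4 (ring A); O–anisoyl; C6–C7; C1–CH3 and C1–C10; C5–C4.
3. Enabling feature: in ring A the oxygens on C2 and C4 are cis across the C3 methylene, C2 sits on the quaternary C1 and C4 carries the isopropyl group, so a peroxy-substituted C2 cation and a 1,1-disubstituted C3=C4 alkene can be joined in one event that makes the C2–C3 bond and both C–O relationships.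
4. Forward: butenolide → conjugate addition (C5) → two lactone alkylations (C1) → lactol/Wittig opening → C6 side chain and anisate → ozonolysis to the C2 methoxy hydroperoxide → silylation → annulation (ring A plus peroxide bridge) → O–O cleavage → ring B by metathesis → angelate.
5. Stereochemistry: C5 by catalysis ((R)-BINAP/Rh); C1 by alkylation anti to the C5 substituent; C6 by Felkin–Anh addition; C2 and C4 in the key step (C5 and the peroxide tether); the (Z)-alkene is bought with angelic acid.

Key step: step 11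

Assumption: the alkenyl pinacol boronate 2 is taken as a catalogue compound.

Step 1
Reactants: 1 furan-2(5H)-one; 2 4,4,5,5-tetramethyl-2-(3-methylbut-1-en-2-yl)-1,3,2-dioxaborolane
Product: 3 (4R)-4-(3-methylbut-1-en-2-yl)dihydrofuran-2(3H)-one
Conditions: [RhCl(C2H4)2]2 (2.5 mol%), (R)-BINAP (5.5 mol%), KOH (0.3 equiv), dioxane/H2O 10:1, 50 °C
Reagents that add atoms: none
Why: Hayashi–Miyaura asymmetric 1,4-addition of an alkenylboron reagent to an unsaturated lactone; the (R)-BINAP–Rh catalyst should deliver the alkenyl group to one enantioface and set C5 (4R in 3), the sense being assigned by analogy with additions to cyclic enones.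

Step 2
Reactants: 3 (4R)-4-(3-methylbut-1-en-2-yl)dihydrofuran-2(3H)-one
Product: 5 (3S,4R)-3-allyl-4-(3-methylbut-1-en-2-yl)dihydrofuran-2(3H)-one, via lithium enolate 4 (not isolated)
Conditions: LiN(i-Pr)2, THF, −78 °C; allyl bromide, −78 → −30 °C
Reagents that add atoms: allyl bromide, C=CCBr
Why: Kinetic lactone enolate alkylation, the allyl group entering anti to the C5 alkenyl group; this centre is re-formed in step 3, so its configuration is not critical.

Step 3
Reactants: 5 (3S,4R)-3-allyl-4-(3-methylbut-1-en-2-yl)dihydrofuran-2(3H)-one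
Product: 7 (3R,4S)-3-allyl-3-methyl-4-(3-methylbut-1-en-2-yl)dihydrofuran-2(3H)-one, via lithium enolate 6 (not isolated)
Conditions: LiN(i-Pr)2, THF, −78 °C; CH3I, DMPU, −78 → 0 °C
Reagents that add atoms: iodomethane, CI
Why: Second enolate alkylation builds the quaternary C1; iodomethane should approach the enolate face anti to the neighbouring alkenyl group, so methyl ends trans and allyl cis to it (1,2-induction in a five-membered ring).

Step 4
Reactants: 7 (3R,4S)-3-allyl-3-methyl-4-(3-methylbut-1-en-2-yl)dihydrofuran-2(3H)-one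
Product: 8 (3R,4S)-3-allyl-3-methyl-4-(3-methylbut-1-en-2-yl)tetrahydrofuran-2-ol (both C2 epimers)
Conditions: i-Bu2AlH (1.1 equiv), CH2Cl2, −78 °C; aq. potassium sodium tartrate
Reagents that add atoms: none
Why: Partial reduction of a lactone to the lactol; the tetrahedral aluminate is stable at −78 °C and collapses only on work-up.

Step 5
Reactants: 8 (3R,4S)-3-allyl-3-methyl-4-(3-methylbut-1-en-2-yl)tetrahydrofuran-2-ol
Product: 9 (2S,3R)-3-(2-methoxyethenyl)-3-methyl-2-(3-methylbut-1-en-2-yl)hex-5-en-1-ol (E/Z mixture)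
Conditions: (methoxymethyl)triphenylphosphonium chloride, KN(SiMe3)2, THF, 0 → 40 °C
Reagents that add atoms: (methoxymethyl)triphenylphosphonium chloride, COC[P+](c1ccccc1)(c1ccccc1)c1ccccc1.[Cl-]
Why: Wittig methoxymethylenation of the open hydroxy-aldehyde form of the lactol; it frees the C6 oxygen and stores C2 as an enol ether whose geometry is of no consequence.

Step 6
Reactants: 9 (2S,3R)-3-(2-methoxyethenyl)-3-methyl-2-(3-methylbut-1-en-2-yl)hex-5-en-1-ol
Product: 10 (2S,3S)-3-(2-methoxyethenyl)-3-methyl-2-(3-methylbut-1-en-2-yl)hex-5-enal (E/Z mixture)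
Conditions: (n-Pr4N)RuO4 (5 mol%), N-methylmorpholine N-oxide, 4 Å molecular sieves, CH2Cl2, 0 °C → rt
Reagents that add atoms: none
Why: Ley–Griffith oxidation of the primary alcohol under near-neutral conditions, chosen so that the enol ether survives and the α-centre (C5) of the β,γ-unsaturated aldehyde is not epimerised.

Step 7
Reactants: 10 (2S,3S)-3-(2-methoxyethenyl)-3-methyl-2-(3-methylbut-1-en-2-yl)hex-5-enal
Product: 11 (4S,5S,6S)-6-(2-methoxyethenyl)-2,6-dimethyl-5-(3-methylbut-1-en-2-yl)nona-1,8-dien-4-ol (E/Z mixture)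
Conditions: 2-methylallylmagnesium chloride, THF, −78 °C; aq. NH4Cl
Reagents that add atoms: 2-methylallylmagnesium chloride, CC(=C)C[Mg]Cl
Why: Grignard addition under Felkin–Anh control; with the quaternary C1 as the large group anti to the nucleophile and the alkenyl group inside, the addition should give the C6 carbinol of the target series (4S in 11).

Step 8
Reactants: 11 (4S,5S,6S)-6-(2-methoxyethenyl)-2,6-dimethyl-5-(3-methylbut-1-en-2-yl)nona-1,8-dien-4-ol
Product: 12 (4S,5S,6S)-6-(2-methoxyethenyl)-2,6-dimethyl-5-(3-methylbut-1-en-2-yl)nona-1,8-dien-4-yl 4-methoxybenzoate (E/Z mixture)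
Conditions: 4-methoxybenzoyl chloride, pyridine, DMAP (cat.), CH2Cl2, 0 °C → rt
Reagents that add atoms: 4-methoxybenzoyl chloride, COc1ccc(cc1)C(Cl)=O
Why: DMAP-catalysed acylation; the anisate is installed before the C2/C4 diol exists, so the two secondary hydroxyls never have to be told apart.

Step 9
Reactants: 12 (4S,5S,6S)-6-(2-methoxyethenyl)-2,6-dimethyl-5-(3-methylbut-1-en-2-yl)nona-1,8-dien-4-yl 4-methoxybenzoate
Product: 14 (4S,5S,6R)-6-[hydroperoxy(methoxy)methyl]-2,6-dimethyl-5-(3-methylbut-1-en-2-yl)nona-1,8-dien-4-yl 4-methoxybenzoate (both epimers at the acetal carbon), via carbonyl oxide 13 (not isolated)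
Conditions: O3 (1.0 equiv, titrated solution in CH2Cl2), CH2Cl2/MeOH 3:1, −78 °C
Reagents that add atoms: ozone, [O-][O+]=O; methanol, CO
Why: Ozonolysis with Criegee fragmentation; the enol ether is the most electron-rich alkene and should be cleaved selectively by one equivalent of ozone to methyl formate and the C2 carbonyl oxide 13, which methanol traps as the α-methoxy hydroperoxide (both C2 epimers converge in step 11).

Step 10
Reactants: 14 (4S,5S,6R)-6-[hydroperoxy(methoxy)methyl]-2,6-dimethyl-5-(3-methylbut-1-en-2-yl)nona-1,8-dien-4-yl 4-methoxybenzoate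
Product: 15 (4S,5S,6R)-6-{methoxy[(triethylsilyl)peroxy]methyl}-2,6-dimethyl-5-(3-methylbut-1-en-2-yl)nona-1,8-dien-4-yl 4-methoxybenzoate (both epimers at the acetal carbon)
Conditions: Et3SiCl, imidazole, DMF, 0 °C
Reagents that add atoms: chlorotriethylsilane, CC[Si](Cl)(CC)CC
Why: O-Silylation of the hydroperoxide, the standard way to silylperoxy acetals; it turns the distal peroxy oxygen into a nucleophile with a silyl leaving group.

Step 11
Reactants: 15 (4S,5S,6R)-6-{methoxy[(triethylsilyl)peroxy]methyl}-2,6-dimethyl-5-(3-methylbut-1-en-2-yl)nona-1,8-dien-4-yl 4-methoxybenzoate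
Product: 18 (1S)-3-methyl-1-[(1R,4R,5R,6S)-5-methyl-1-(propan-2-yl)-5-(prop-2-en-1-yl)-2,3-dioxabicyclo[2.2.1]heptan-6-yl]but-3-en-1-yl 4-methoxybenzoate, via peroxycarbenium ion 16 (not isolated), via cyclopentyl cation 17 (not isolated)
Conditions: SnCl4 (1.2 equiv), CH2Cl2, −78 °C; aq. NaHCO3
Reagents that add atoms: none
Why: Proposed new method: SnCl4 ionises the C2–OMe bond of 15 to the peroxycarbenium ion 16 (not enolisable, because C1 is quaternary), the CH2 terminus (C3) of the 1,1-disubstituted alkene attacks C2 to give the tertiary cation 17 at C4, and the silylperoxy oxygen closes onto C4 with loss of Et3SiCl. The closest known reaction type is the intermolecular Lewis acid-promoted [3+2] annulation of silylperoxy acetals with alkenes to 1,2-dioxolanes, and the carbocycle-forming half has the topology of the Lewis acid-promoted cyclisation of 2-substituted allylsilanes onto tethered carbonyl groups (methylenecyclopentane annulation), but the intramolecular, bridged combination has not been described. Ring A closes at C2–C3 by attack on the exocyclic C=O+ bond with both alkene carbons inside the new ring (5-exo-trig at C2, endo with respect to the alkene), and the dioxolane closes by 5-exo capture of the cation, which together give the 2,3-dioxabicyclo[2.2.1]heptane. C2 is controlled by C5: in the C–C bond-forming transition state the C5–H bond should eclipse the isopropyl group (1,2-allylic strain), C1 lies on one face and the C6 side chain on the other face of the alkene, and the bulky O–OSiEt3 group points away from the forming ring, so that the C2–O bond emerges cis to the C6 side chain and to the C1 methyl group. C4 is controlled by the tether, since the peroxy oxygen can reach the cation only on the face that carries C2–O, which makes the two C–O bonds cis and places the isopropyl group trans to the C6 side chain (the anisoyl carbonyl on the same face would be a convergent second trap). The step needs site selectivity for C3=C4 over the allyl and 2-methylallyl groups, secured by the five-membered closure to a tertiary cation (the alternatives are a secondary cation or a seven-membered ring), and C–OMe ionisation in preference to O–O heterolysis, secured by the more basic ether oxygen at −78 °C.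

Step 12
Reactants: 18 (1S)-3-methyl-1-[(1R,4R,5R,6S)-5-methyl-1-(propan-2-yl)-5-(prop-2-en-1-yl)-2,3-dioxabicyclo[2.2.1]heptan-6-yl]but-3-en-1-yl 4-methoxybenzoate
Product: 19 (1S)-1-[(1S,2R,3R,5R)-3,5-dihydroxy-2-methyl-5-(propan-2-yl)-2-(prop-2-en-1-yl)cyclopentyl]-3-methylbut-3-en-1-yl 4-methoxybenzoate
Conditions: Zn dust, AcOH, THF, 0 °C → rt
Reagents that add atoms: none
Why: Reductive cleavage of the O–O bond by zinc in acetic acid; neither C–O bond is touched, so the cis-1,3-diol keeps the configuration set in step 11, and the alkenes and the aryl ester are inert.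

Step 13
Reactants: 19 (1S)-1-[(1S,2R,3R,5R)-3,5-dihydroxy-2-methyl-5-(propan-2-yl)-2-(prop-2-en-1-yl)cyclopentyl]-3-methylbut-3-en-1-yl 4-methoxybenzoate
Product: 20 (1R,3R,3aS,4S,8aR)-1,3-dihydroxy-6,8a-dimethyl-3-(propan-2-yl)-1,2,3,3a,4,5,8,8a-octahydroazulen-4-yl 4-methoxybenzoate
Conditions: second-generation Grubbs catalyst, RuCl2(=CHPh)(PCy3)(H2IMes) (5 mol%), CH2Cl2 (2 mM), 40 °C
Reagents that add atoms: none
Why: Ring-closing metathesis between the allyl and 2-methylallyl groups closes ring B with the trisubstituted C8=C9 alkene; ethene is lost and no stereocentre is formed.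

Step 14
Reactants: 20 (1R,3R,3aS,4S,8aR)-1,3-dihydroxy-6,8a-dimethyl-3-(propan-2-yl)-1,2,3,3a,4,5,8,8a-octahydroazulen-4-yl 4-methoxybenzoate
Product: 21 (1R,3R,3aS,4S,8aR)-3-hydroxy-6,8a-dimethyl-1-{[(2Z)-2-methylbut-2-enoyl]oxy}-3-(propan-2-yl)-1,2,3,3a,4,5,8,8a-octahydroazulen-4-yl 4-methoxybenzoate (CNP0204191.1)
Conditions: angelic acid, 2,4,6-trichlorobenzoyl chloride, Et3N, toluene, rt; then 20, toluene, 80 °C
Reagents that add atoms: angelic acid, C/C=C(/C)C(O)=O
Why: Yamaguchi esterification through the mixed anhydride, a protocol that should keep the (Z)-geometry; only the secondary C2 hydroxyl should react, the tertiary C4 hydroxyl being too hindered.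

**Compound list**

1 | furan-2(5H)-one | O=C1OCC=C1 | starting material
2 | 4,4,5,5-tetramethyl-2-(3-methylbut-1-en-2-yl)-1,3,2-dioxaborolane | C=C(C(C)C)B1OC(C)(C)C(C)(C)O1 | starting material
3 | (4R)-4-(3-methylbut-1-en-2-yl)dihydrofuran-2(3H)-one | C=C(C(C)C)[C@H]1CC(=O)OC1 | intermediate
4 | lithium enolate of 3, lithium (3R)-3-(3-methylbut-1-en-2-yl)-2,3-dihydrofuran-5-olate | C=C(C(C)C)[C@H]1C=C([O-])OC1.[Li+] | intermediate
5 | (3S,4R)-3-allyl-4-(3-methylbut-1-en-2-yl)dihydrofuran-2(3H)-one | C=C(C(C)C)[C@H]1[C@H](CC=C)C(=O)OC1 | intermediate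
6 | lithium enolate of 5 | C=C(C(C)C)[C@H]1C(CC=C)=C([O-])OC1.[Li+] | intermediate
7 | (3R,4S)-3-allyl-3-methyl-4-(3-methylbut-1-en-2-yl)dihydrofuran-2(3H)-one | C=C(C(C)C)[C@H]1[C@@](C)(CC=C)C(=O)OC1 | intermediate
8 | (3R,4S)-3-allyl-3-methyl-4-(3-methylbut-1-en-2-yl)tetrahydrofuran-2-ol, both C2 epimers | C=C(C(C)C)[C@H]1[C@@](C)(CC=C)C(O)OC1 | intermediate
9 | (2S,3R)-3-(2-methoxyethenyl)-3-methyl-2-(3-methylbut-1-en-2-yl)hex-5-en-1-ol, E/Z mixture | COC=C[C@](C)(CC=C)[C@@H](CO)C(=C)C(C)C | intermediate
10 | (2S,3S)-3-(2-methoxyethenyl)-3-methyl-2-(3-methylbut-1-en-2-yl)hex-5-enal, E/Z mixture | COC=C[C@](C)(CC=C)[C@@H](C=O)C(=C)C(C)C | intermediate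
11 | (4S,5S,6S)-6-(2-methoxyethenyl)-2,6-dimethyl-5-(3-methylbut-1-en-2-yl)nona-1,8-dien-4-ol, E/Z mixture | COC=C[C@](C)(CC=C)[C@@H]([C@@H](O)CC(C)=C)C(=C)C(C)C | intermediate
12 | (4S,5S,6S)-6-(2-methoxyethenyl)-2,6-dimethyl-5-(3-methylbut-1-en-2-yl)nona-1,8-dien-4-yl 4-methoxybenzoate, E/Z mixture | COC=C[C@](C)(CC=C)[C@@H]([C@@H](OC(=O)c1ccc(OC)cc1)CC(C)=C)C(=C)C(C)C | intermediate
13 | C2 carbonyl oxide formed from 12 (O-oxide of the C2 aldehyde) | [O-][O+]=C[C@](C)(CC=C)[C@@H]([C@@H](OC(=O)c1ccc(OC)cc1)CC(C)=C)C(=C)C(C)C | intermediate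
14 | (4S,5S,6R)-6-[hydroperoxy(methoxy)methyl]-2,6-dimethyl-5-(3-methylbut-1-en-2-yl)nona-1,8-dien-4-yl 4-methoxybenzoate, both epimers at the acetal carbon | COC(OO)[C@](C)(CC=C)[C@@H]([C@@H](OC(=O)c1ccc(OC)cc1)CC(C)=C)C(=C)C(C)C | intermediate
15 | (4S,5S,6R)-6-{methoxy[(triethylsilyl)peroxy]methyl}-2,6-dimethyl-5-(3-methylbut-1-en-2-yl)nona-1,8-dien-4-yl 4-methoxybenzoate, both epimers at the acetal carbon | COC(OO[Si](CC)(CC)CC)[C@](C)(CC=C)[C@@H]([C@@H](OC(=O)c1ccc(OC)cc1)CC(C)=C)C(=C)C(C)C | intermediate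
16 | C2 peroxycarbenium ion (O-triethylsilylperoxy oxocarbenium) formed from 15 | CC[Si](CC)(CC)O[O+]=C[C@](C)(CC=C)[C@@H]([C@@H](OC(=O)c1ccc(OC)cc1)CC(C)=C)C(=C)C(C)C | intermediate
17 | tertiary C4 cyclopentyl cation with the C2 triethylsilylperoxy group cis to the C6 side chain | CC[Si](CC)(CC)OO[C@@H]1C[C+](C(C)C)[C@H]([C@@H](OC(=O)c2ccc(OC)cc2)CC(C)=C)[C@@]1(C)CC=C | intermediate
18 | (1S)-3-methyl-1-[(1R,4R,5R,6S)-5-methyl-1-(propan-2-yl)-5-(prop-2-en-1-yl)-2,3-dioxabicyclo[2.2.1]heptan-6-yl]but-3-en-1-yl 4-methoxybenzoate | O1[C@@H]2C[C@@](O1)(C(C)C)[C@H]([C@@H](OC(=O)c3ccc(OC)cc3)CC(C)=C)[C@@]2(C)CC=C | intermediate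
19 | (1S)-1-[(1S,2R,3R,5R)-3,5-dihydroxy-2-methyl-5-(propan-2-yl)-2-(prop-2-en-1-yl)cyclopentyl]-3-methylbut-3-en-1-yl 4-methoxybenzoate | O[C@@H]1C[C@@](O)(C(C)C)[C@H]([C@@H](OC(=O)c2ccc(OC)cc2)CC(C)=C)[C@@]1(C)CC=C | intermediate
20 | (1R,3R,3aS,4S,8aR)-1,3-dihydroxy-6,8a-dimethyl-3-(propan-2-yl)-1,2,3,3a,4,5,8,8a-octahydroazulen-4-yl 4-methoxybenzoate | O[C@@H]1C[C@@](O)(C(C)C)[C@@H]2[C@@H](OC(=O)c3ccc(OC)cc3)CC(C)=CC[C@]21C | intermediate
21 | (1R,3R,3aS,4S,8aR)-3-hydroxy-6,8a-dimethyl-1-{[(2Z)-2-methylbut-2-enoyl]oxy}-3-(propan-2-yl)-1,2,3,3a,4,5,8,8a-octahydroazulen-4-yl 4-methoxybenzoate | C/C=C(/C)C(=O)O[C@@H]1C[C@@](O)(C(C)C)[C@@H]2[C@@H](OC(=O)c3ccc(OC)cc3)CC(C)=CC[C@]21C | target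

Total step count: 14. Longest linear sequence: 14 steps (1 → 21).

**Steps most likely to fail**

Step 11 (proposed new method). Three processes may defeat it. The first is O–O heterolysis with 1,2-shift of the tertiary C1 to oxygen (Criegee-type) in place of C–OMe ionisation. The second is a hydride shift from the isopropyl methine, or proton loss, in the cation before the peroxy oxygen closes. The third is closure through the transition state that holds the peroxy group over the alkene, which would invert C2 and C4 together. The fallback uses known reaction types and gives up the peroxide tether. It sets out from 14, which PPh3 reduces to the aldehyde (4S,5S,6R)-6-formyl-2,6-dimethyl-5-(3-methylbut-1-en-2-yl)nona-1,8-dien-4-yl 4-methoxybenzoate F1. Me2AlCl in CH2Cl2 at −78 °C should then bring about a conventional Prins cyclisation of the complexed aldehyde onto the same 1,1-disubstituted alkene. The tertiary cation is taken up on the C6 face by the carbonyl oxygen of the neighbouring ester, giving the ring-fused 2-(4-methoxyphenyl)-1,3-dioxan-2-ylium ion F2. Aqueous work-up opens F2 to the tertiary alcohol and the secondary ester, and the route is rejoined at 19. This fallback still depends on the same C2–C3 bond formation, so it answers failure of the peroxide chemistry but not a failure of the carbocycle closure itself.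

Step 9. Ozone may not stop at the enol ether and may go on to cleave the 1,1-disubstituted and monosubstituted alkenes. The fallback sets out from 12. Sensitised photo-oxygenation (O2, tetraphenylporphyrin, hν, CH2Cl2, −78 °C) should add singlet oxygen only to the enol ether, which has no allylic hydrogen and so reacts by [2+2] cycloaddition, while the simple alkenes react far more slowly. This gives (4S,5S,6R)-6-(4-methoxy-1,2-dioxetan-3-yl)-2,6-dimethyl-5-(3-methylbut-1-en-2-yl)nona-1,8-dien-4-yl 4-methoxybenzoate F3, which on warming splits into methyl formate and the aldehyde F1. HC(OMe)3 with pyridinium p-toluenesulfonate in MeOH converts F1 into (4S,5S,6R)-6-(dimethoxymethyl)-2,6-dimethyl-5-(3-methylbut-1-en-2-yl)nona-1,8-dien-4-yl 4-methoxybenzoate F4. Acid-catalysed exchange with anhydrous ethereal H2O2 then gives 14, where the route is rejoined.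

Step 7. Facial selectivity in the addition to the α-branched aldehyde may be poor or reversed, and the basic reagent may epimerise C5 or move the C3=C4 double bond into conjugation. The fallback sets out from 10. The addition is run under non-basic Barbier conditions (2-methylallyl bromide, indium powder, THF/H2O) and the two C6 epimers are separated. Compound 11 goes on as planned. The epimer (4R,5S,6S)-6-(2-methoxyethenyl)-2,6-dimethyl-5-(3-methylbut-1-en-2-yl)nona-1,8-dien-4-ol F5 is esterified with inversion at C6 (Mitsunobu reaction: 4-methoxybenzoic acid, PPh3, diisopropyl azodicarboxylate). Both epimers thus converge on 12, where the route is rejoined.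

Further compounds
F1 | step 11 | (4S,5S,6R)-6-formyl-2,6-dimethyl-5-(3-methylbut-1-en-2-yl)nona-1,8-dien-4-yl 4-methoxybenzoate | O=C[C@](C)(CC=C)[C@@H]([C@@H](OC(=O)c1ccc(OC)cc1)CC(C)=C)C(=C)C(C)C
F2 | step 11 | 2-(4-methoxyphenyl)-1,3-dioxan-2-ylium ion fused to ring A at C4–C5 (O1 on C4, O3 on C6), C2 hydroxyl drawn free | O[C@@H]1C[C@]2(C(C)C)OC(c3ccc(OC)cc3)=[O+][C@@H](CC(C)=C)[C@@H]2[C@@]1(C)CC=C
F3 | step 9 | (4S,5S,6R)-6-(4-methoxy-1,2-dioxetan-3-yl)-2,6-dimethyl-5-(3-methylbut-1-en-2-yl)nona-1,8-dien-4-yl 4-methoxybenzoate | COC1OOC1[C@](C)(CC=C)[C@@H]([C@@H](OC(=O)c2ccc(OC)cc2)CC(C)=C)C(=C)C(C)C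
F4 | step 9 | (4S,5S,6R)-6-(dimethoxymethyl)-2,6-dimethyl-5-(3-methylbut-1-en-2-yl)nona-1,8-dien-4-yl 4-methoxybenzoate | COC(OC)[C@](C)(CC=C)[C@@H]([C@@H](OC(=O)c1ccc(OC)cc1)CC(C)=C)C(=C)C(C)C
F5 | step 7 | (4R,5S,6S)-6-(2-methoxyethenyl)-2,6-dimethyl-5-(3-methylbut-1-en-2-yl)nona-1,8-dien-4-ol | COC=C[C@](C)(CC=C)[C@@H]([C@H](O)CC(C)=C)C(=C)C(C)C
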